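**Retrosynthetic overview**

1. The strategy rests on one feature: in each flavan half, ring A carries a phenolic oxygen (O1, O1') that is separated from a phenyl-bearing benzylic carbon (C2, C2') only by C3–C4 (C3'–C4'), and the halves are joined solely through the C4–O–C4' ether. Both rings C can therefore stay open until the end.
2. After removal of the C5 benzyl ether, O1–C2 and O1'–C2' are cut together. This leads to an acyclic (R,R)-bis(1-aryl-3-phenylallyl) ether bis-phenol. Cobalt-hydride hydrogen-atom transfer to C3 and C3', with capture of C2 and C2' by the phenols, closes both rings C in one operation. This is the only ring-forming event; rings A and the phenyl rings are bought in.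
3. C4'–O is made by iridium/phosphoramidite allylic etherification of the unit B cinnamyl-type carbonate with the copper alkoxide of the unit A alcohol. The vinyl group formed is phenylated by a Heck reaction, not by styrene cross-metathesis, because the 1,6-diene would ring-close to a 2,5-dihydrofuran.
4. C4 is set by asymmetric (E)-styrylzinc addition to the unit A aldehyde, which gives the (R)-carbinol with its styrene already in place.
5. Both aldehydes come from 3,4,5-trimethoxyphenol by ortho-formylation. Unit A is differentiated by chelation-directed demethylation, silylation of the less hindered phenol (future O1) and benzylation of the other (future C5–OH).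

Key step: step 13

Assumption (chemistry): the sense of induction known for (+)-MIB and for the (Ra,R,R) phosphoramidite with simple aryl substrates is taken to hold for the 2,6-dioxygenated aryl groups; if it does not, the antipodal ligand is used in that step.

**Route**

Step 1
Reactants: 1 3,4,5-trimethoxyphenol
Product: 2 6-hydroxy-2,3,4-trimethoxybenzaldehyde
Conditions: MgCl2, Et3N, (CH2O)n, MeCN, reflux; aq. HCl
Reagents that add atoms: paraformaldehyde (as formaldehyde), C=O
Why: Casnati–Skattebøl ortho-formylation, in which the magnesium phenoxide delivers formaldehyde to the carbon next to the hydroxyl group and a second formaldehyde oxidises the benzylic alkoxide, can give only one aldehyde because the two free ring positions of 1 are equivalent.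

Step 2
Reactants: 2 6-hydroxy-2,3,4-trimethoxybenzaldehyde
Product: 3 2,3,4-trimethoxy-6-(triisopropylsilyloxy)benzaldehyde
Conditions: TIPSCl, imidazole, DMF, rt to 40 °C
Reagents that add atoms: chlorotriisopropylsilane, CC(C)[Si](Cl)(C(C)C)C(C)C
Why: Silyl ether formation on the hydrogen-bonded phenol; the triisopropylsilyl group is chosen because it should withstand the olefination, hydride and organometallic steps and is removed at the end by fluoride without acid.

Step 3
Reactants: 3 2,3,4-trimethoxy-6-(triisopropylsilyloxy)benzaldehyde; 4 triethyl phosphonoacetate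
Product: 5 ethyl (E)-3-[2,3,4-trimethoxy-6-(triisopropylsilyloxy)phenyl]prop-2-enoate
Conditions: LiCl, DBU, MeCN, rt
Reagents that add atoms: none
Why: Horner–Wadsworth–Emmons olefination under Masamune–Roush conditions should give the E enoate from the hindered aldehyde while the mild amine base leaves the aryl silyl ether intact.

Step 4
Reactants: 5 ethyl (E)-3-[2,3,4-trimethoxy-6-(triisopropylsilyloxy)phenyl]prop-2-enoate
Product: 6 (E)-3-[2,3,4-trimethoxy-6-(triisopropylsilyloxy)phenyl]prop-2-en-1-ol
Conditions: i-Bu2AlH, CH2Cl2, −78 °C; aq. Rochelle salt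
Reagents that add atoms: none
Why: 1,2-Reduction of the enoate by i-Bu2AlH at low temperature should give the allylic alcohol without touching the alkene or the silyl ether.

Step 5
Reactants: 6 (E)-3-[2,3,4-trimethoxy-6-(triisopropylsilyloxy)phenyl]prop-2-en-1-ol
Product: 7 tert-butyl (E)-3-[2,3,4-trimethoxy-6-(triisopropylsilyloxy)phenyl]prop-2-en-1-yl carbonate
Conditions: Boc2O, DMAP (cat.), CH2Cl2, 0 °C to rt
Reagents that add atoms: di-tert-butyl dicarbonate, CC(C)(C)OC(=O)OC(=O)OC(C)(C)C
Why: O-Acylation with Boc2O under nucleophilic catalysis gives the linear allylic carbonate needed for iridium-catalysed substitution, the tert-butoxide that it later releases being a poor competing nucleophile.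

Step 6
Reactants: 2 6-hydroxy-2,3,4-trimethoxybenzaldehyde
Product: 8 2,6-dihydroxy-3,4-dimethoxybenzaldehyde
Conditions: BCl3 (ca. 2.2 equiv), CH2Cl2, −78 to 0 °C; H2O
Reagents that add atoms: none
Why: Chelation-directed ether cleavage: boron bound to the formyl oxygen activates only the methoxy group ortho to it (six-membered chelate), so chloride removes that methyl group and the 3- and 4-methoxy groups stay, provided the reaction is stopped before the 3-methoxy group next to the new borate is attacked.

Step 7
Reactants: 8 2,6-dihydroxy-3,4-dimethoxybenzaldehyde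
Product: 9 2-hydroxy-3,4-dimethoxy-6-(triisopropylsilyloxy)benzaldehyde
Conditions: TIPSCl (1.05 equiv), imidazole, CH2Cl2, 0 °C
Reagents that add atoms: chlorotriisopropylsilane, CC(C)[Si](Cl)(C(C)C)C(C)C
Why: Site-selective silylation: the 6-hydroxyl flanked by C5–H is far more accessible to the bulky silyl chloride than the 2-hydroxyl flanked by the 3-methoxy group, and the remaining hydroxyl is deactivated by its hydrogen bond to the formyl group.

Step 8
Reactants: 9 2-hydroxy-3,4-dimethoxy-6-(triisopropylsilyloxy)benzaldehyde
Product: 10 2-(benzyloxy)-3,4-dimethoxy-6-(triisopropylsilyloxy)benzaldehyde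
Conditions: BnOH, PPh3, DIAD, THF, 0 °C to rt
Reagents that add atoms: benzyl alcohol, OCc1ccccc1
Why: Mitsunobu etherification of the acidic, chelated phenol with benzyl alcohol proceeds under neutral conditions, which avoids the carbonate bases that could cleave the aryl silyl ether.

Step 9
Reactants: 10 2-(benzyloxy)-3,4-dimethoxy-6-(triisopropylsilyloxy)benzaldehyde; 11 phenylacetylene
Product: 14 (1R,2E)-1-[2-(benzyloxy)-3,4-dimethoxy-6-(triisopropylsilyloxy)phenyl]-3-phenylprop-2-en-1-ol, via (E)-dicyclohexyl(styryl)borane 12 (not isolated), via (E)-ethyl(styryl)zinc 13 (not isolated)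
Conditions: Cy2BH (from BH3·SMe2, cyclohexene), toluene, 0 °C to rt; Et2Zn, −78 °C; (+)-MIB (10 mol%), then 10, −20 to 0 °C; aq. NH4Cl
Reagents that add atoms: none
Why: Catalytic asymmetric alkenylzinc addition to an aldehyde (syn hydroboration of the alkyne fixes the E geometry, boron-to-zinc exchange gives the alkenyl(ethyl)zinc, and the amino alcohol ligand (+)-MIB, (2R)-3-exo-morpholinoisoborneol, directs the alkenyl group to the Re face of the formyl group), which should set C4 as (R).

Step 10
Reactants: 14 (1R,2E)-1-[2-(benzyloxy)-3,4-dimethoxy-6-(triisopropylsilyloxy)phenyl]-3-phenylprop-2-en-1-ol; 7 tert-butyl (E)-3-[2,3,4-trimethoxy-6-(triisopropylsilyloxy)phenyl]prop-2-en-1-yl carbonate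
Product: 17 (1R,2E)-1-[2-(benzyloxy)-3,4-dimethoxy-6-(triisopropylsilyloxy)phenyl]-3-phenylprop-2-en-1-yl (1R)-1-[2,3,4-trimethoxy-6-(triisopropylsilyloxy)phenyl]prop-2-en-1-yl ether, via lithium alkoxide of the unit A alcohol 15 (not isolated), via copper alkoxide of the unit A alcohol 16 (not isolated)
Conditions: n-BuLi, THF, −78 °C; CuI, −78 to 0 °C; then 7, [Ir(cod)Cl]2 (2 mol%), (Ra,R,R)-O,O'-(1,1'-binaphthalene-2,2'-diyl) N,N-bis[1-(2-methoxyphenyl)ethyl]phosphoramidite (4 mol%), THF, rt
Reagents that add atoms: none
Why: Iridium-catalysed asymmetric allylic etherification with a copper alkoxide: the allyliridium intermediate formed from 7 is attacked at its aryl-bearing terminus to give the branched ether, the (Ra,R,R) ligand setting C4' as (R) under catalyst control while C4 of the alkoxide is untouched, and the low-temperature lithium-to-copper exchange on a triisopropylsilyl ether guards against O-to-O silyl migration.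

Step 11
Reactants: 17 the mixed ether of step 10 (unit A styryl, unit B vinyl); 18 iodobenzene
Product: 19 bis[(1R,2E)-1-aryl-3-phenylprop-2-en-1-yl] ether in which the aryl groups are 2-(benzyloxy)-3,4-dimethoxy-6-(triisopropylsilyloxy)phenyl (unit A) and 2,3,4-trimethoxy-6-(triisopropylsilyloxy)phenyl (unit B)
Conditions: Pd(OAc)2 (5 mol%), Bu4NCl, NaHCO3, DMF, 60 °C
Reagents that add atoms: none
Why: Mizoroki–Heck arylation under ligand-free phase-transfer (Jeffery) conditions: phenylpalladium iodide adds to the unhindered terminal vinyl group with phenyl at the terminal carbon and syn β-hydride elimination of a benzylic hydrogen gives the E styrene, whereas the internal alkene of unit A is too hindered to insert and the mild bicarbonate base leaves the silyl ethers and the central ether alone.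

Step 12
Reactants: 19 the bis(triisopropylsilyl) ether of step 11
Product: 20 (1R,2E)-1-[2-(benzyloxy)-6-hydroxy-3,4-dimethoxyphenyl]-3-phenylprop-2-en-1-yl (1R,2E)-1-(6-hydroxy-2,3,4-trimethoxyphenyl)-3-phenylprop-2-en-1-yl ether
Conditions: Bu4NF, AcOH, THF, 0 °C; used directly in step 13
Reagents that add atoms: none
Why: Fluoride cleavage of both aryl silyl ethers, buffered with acetic acid so that no free phenoxide can expel the benzylic alkoxide (ortho-quinone methide formation) or isomerise the ether.

Step 13
Reactants: 20 the (R,R) bis-phenol of step 12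
Product: 23 (2S,4R)-5-(benzyloxy)-6,7-dimethoxy-2-phenylchroman-4-yl (2S,4R)-5,6,7-trimethoxy-2-phenylchroman-4-yl ether (5-O-benzyl ether of the target), via mono-closed ether (ring C of unit A formed) 21 (not isolated), via mono-closed ether (ring C of unit B formed) 22 (not isolated)
Conditions: Co(salen) [C32H46CoN2O2, N,N'-bis(3,5-di-tert-butylsalicylidene)ethane-1,2-diaminocobalt, divalent cobalt; 10 mol%], N-fluoro-2,4,6-trimethylpyridinium tetrafluoroborate (2.4 equiv), PhSiH3 (2.4 equiv), PhCF3, 0 °C to rt, argon
Reagents that add atoms: none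
Why: The divalent cobalt complex is oxidised by the N-fluoropyridinium salt to a fluoride of trivalent cobalt, which PhSiH3 converts into a cobalt hydride; hydrogen-atom transfer to C3 and to C3' gives the phenyl-stabilised C2 and C2' radicals, which are taken up by cobalt and oxidised to alkyl complexes of tetravalent cobalt, and these cation equivalents are displaced by the ortho phenols O1 and O1'. The closest known reaction type is the cobalt-catalysed Mukaiyama-type HAT/radical–polar crossover hydroalkoxylation of alkenes by tethered alcohols and phenols, run here on two styrenes in one flask. Each ring C closes in a six-membered mode by O1-to-C2 bond formation (6-endo with respect to the former C2=C3 bond), the regiochemistry being fixed because hydrogen goes to C3 and only the benzylic C2 can carry the radical or the cation. The new centres C2 and C2' are set by substrate control from the (R) centres C4 and C4': the benzylic centre is planar or stereolabile when it is attacked, and the chair-like transition state with phenyl equatorial and the C4–O bond axial, which keeps that bond out of the plane of ring A and away from the C5 substituent (allylic 1,3-strain), should lead to 2,4-trans and hence to (2S) and (2'S). The step needs chemoselectivity for the free phenols over the benzyl ether oxygen at C5, which could reach C2 through a ring of the same size; this is secured because a phenol that can give its proton to the liberated 2,4,6-trimethylpyridine is a much better nucleophile than a hindered aryl alkyl ether. It also needs the doubly benzylic C4–O–C4' ether to survive, which is secured because no acid stronger than the pyridinium salt is present.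

Step 14
Reactants: 23 the 5-O-benzyl ether of step 13
Product: 24 beilschmieflavonoid B, (2S,4R)-6,7-dimethoxy-2-phenyl-4-{[(2S,4R)-5,6,7-trimethoxy-2-phenylchroman-4-yl]oxy}chroman-5-ol
Conditions: Pd/C (10%), 1,4-cyclohexadiene, EtOAc–EtOH, rt
Reagents that add atoms: none
Why: Catalytic transfer hydrogenolysis should cleave the aryl benzyl ether far faster than the benzylic C2–O1 and C4–O–C4' bonds of the flavan units under neutral conditions with a limited hydrogen supply, so that only the C5 hydroxyl is unveiled.

**Compound list**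

1 | 3,4,5-trimethoxyphenol | COc1cc(O)cc(OC)c1OC | starting material
2 | 6-hydroxy-2,3,4-trimethoxybenzaldehyde | O=Cc1c(O)cc(OC)c(OC)c1OC | intermediate
3 | 2,3,4-trimethoxy-6-(triisopropylsilyloxy)benzaldehyde | O=Cc1c(O[Si](C(C)C)(C(C)C)C(C)C)cc(OC)c(OC)c1OC | intermediate
4 | triethyl phosphonoacetate | CCOC(=O)CP(=O)(OCC)OCC | starting material
5 | ethyl (E)-3-[2,3,4-trimethoxy-6-(triisopropylsilyloxy)phenyl]prop-2-enoate | CCOC(=O)/C=C/c1c(O[Si](C(C)C)(C(C)C)C(C)C)cc(OC)c(OC)c1OC | intermediate
6 | (E)-3-[2,3,4-trimethoxy-6-(triisopropylsilyloxy)phenyl]prop-2-en-1-ol | OC/C=C/c1c(O[Si](C(C)C)(C(C)C)C(C)C)cc(OC)c(OC)c1OC | intermediate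
7 | tert-butyl (E)-3-[2,3,4-trimethoxy-6-(triisopropylsilyloxy)phenyl]prop-2-en-1-yl carbonate | CC(C)(C)OC(=O)OC/C=C/c1c(O[Si](C(C)C)(C(C)C)C(C)C)cc(OC)c(OC)c1OC | intermediate
8 | 2,6-dihydroxy-3,4-dimethoxybenzaldehyde | O=Cc1c(O)cc(OC)c(OC)c1O | intermediate
9 | 2-hydroxy-3,4-dimethoxy-6-(triisopropylsilyloxy)benzaldehyde | O=Cc1c(O[Si](C(C)C)(C(C)C)C(C)C)cc(OC)c(OC)c1O | intermediate
10 | 2-(benzyloxy)-3,4-dimethoxy-6-(triisopropylsilyloxy)benzaldehyde | O=Cc1c(O[Si](C(C)C)(C(C)C)C(C)C)cc(OC)c(OC)c1OCc1ccccc1 | intermediate
11 | phenylacetylene | C#Cc1ccccc1 | starting material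
12 | (E)-dicyclohexyl(styryl)borane | C1CCCCC1B(/C=C/c1ccccc1)C1CCCCC1 | intermediate
13 | (E)-ethyl(styryl)zinc | CC[Zn]/C=C/c1ccccc1 | intermediate
14 | (1R,2E)-1-[2-(benzyloxy)-3,4-dimethoxy-6-(triisopropylsilyloxy)phenyl]-3-phenylprop-2-en-1-ol | COc1cc(O[Si](C(C)C)(C(C)C)C(C)C)c(c(OCc2ccccc2)c1OC)[C@H](O)/C=C/c1ccccc1 | intermediate
15 | lithium alkoxide of 14 | COc1cc(O[Si](C(C)C)(C(C)C)C(C)C)c(c(OCc2ccccc2)c1OC)[C@H](O[Li])/C=C/c1ccccc1 | intermediate
16 | copper alkoxide of 14 (monovalent copper) | COc1cc(O[Si](C(C)C)(C(C)C)C(C)C)c(c(OCc2ccccc2)c1OC)[C@H](O[Cu])/C=C/c1ccccc1 | intermediate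
17 | (1R,2E)-1-[2-(benzyloxy)-3,4-dimethoxy-6-(triisopropylsilyloxy)phenyl]-3-phenylprop-2-en-1-yl (1R)-1-[2,3,4-trimethoxy-6-(triisopropylsilyloxy)phenyl]prop-2-en-1-yl ether | COc1cc(O[Si](C(C)C)(C(C)C)C(C)C)c(c(OCc2ccccc2)c1OC)[C@H](O[C@H](C=C)c1c(O[Si](C(C)C)(C(C)C)C(C)C)cc(OC)c(OC)c1OC)/C=C/c1ccccc1 | intermediate
18 | iodobenzene | Ic1ccccc1 | starting material
19 | (R,R)-bis(1-aryl-3-phenylallyl) ether, both alkenes E, both phenols as triisopropylsilyl ethers, unit A with 2-benzyloxy | COc1cc(O[Si](C(C)C)(C(C)C)C(C)C)c(c(OCc2ccccc2)c1OC)[C@H](O[C@H](/C=C/c1ccccc1)c1c(O[Si](C(C)C)(C(C)C)C(C)C)cc(OC)c(OC)c1OC)/C=C/c1ccccc1 | intermediate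
20 | (1R,2E)-1-[2-(benzyloxy)-6-hydroxy-3,4-dimethoxyphenyl]-3-phenylprop-2-en-1-yl (1R,2E)-1-(6-hydroxy-2,3,4-trimethoxyphenyl)-3-phenylprop-2-en-1-yl ether | COc1cc(O)c(c(OCc2ccccc2)c1OC)[C@H](O[C@H](/C=C/c1ccccc1)c1c(O)cc(OC)c(OC)c1OC)/C=C/c1ccccc1 | intermediate
21 | mono-closed ether, ring C of unit A formed (2S,4R), unit B still the open (R,E) phenol | COc1cc2c(c(OCc3ccccc3)c1OC)[C@H](O[C@H](/C=C/c1ccccc1)c1c(O)cc(OC)c(OC)c1OC)C[C@@H](c1ccccc1)O2 | intermediate
22 | mono-closed ether, ring C of unit B formed (2S,4R), unit A still the open (R,E) phenol | COc1cc(O)c(c(OCc2ccccc2)c1OC)[C@H](O[C@@H]1C[C@@H](c2ccccc2)Oc2cc(OC)c(OC)c(OC)c21)/C=C/c1ccccc1 | intermediate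
23 | (2S,4R)-5-(benzyloxy)-6,7-dimethoxy-2-phenylchroman-4-yl (2S,4R)-5,6,7-trimethoxy-2-phenylchroman-4-yl ether | COc1cc2c(c(OCc3ccccc3)c1OC)[C@H](O[C@@H]1C[C@@H](c3ccccc3)Oc3cc(OC)c(OC)c(OC)c31)C[C@@H](c1ccccc1)O2 | intermediate
24 | beilschmieflavonoid B | COc1cc2c(c(O)c1OC)[C@H](O[C@@H]1C[C@@H](c3ccccc3)Oc3cc(OC)c(OC)c(OC)c31)C[C@@H](c1ccccc1)O2 | target

**Step count and risks**

Total step count: 14. Longest linear sequence: 10 steps (steps 1, 6, 7, 8, 9, 10, 11, 12, 13, 14; the unit B branch through steps 1 to 5 is equally long).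

Steps most likely to fail:

1. Step 13. Closure through the less favoured chair at one or both rings would erode the 2,4-trans relationship. A second hydrogen transfer to the benzylic radical would simply reduce an alkene. The benzyl ether oxygen could compete with the phenol for C2. The N-fluoro oxidant could fluorinate the electron-rich rings A. Fallback, an ionic two-stage closure by known chemistry that sets out from 20: treatment with PhSeCl and K2CO3 in CH2Cl2 at −78 °C should open each seleniranium ion at the benzylic carbon by the ortho phenol (anti addition, same chair preference) to give the 3,3'-bis(phenylselanyl) derivative of 23 with 2,3-trans and 3,4-cis substituents in each ring, F1. Radical deselenation with (Me3Si)3SiH and AIBN in toluene at 80 °C then comes back to the route at 23.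

2. Step 10. The 2,6-dioxygenated aryl group may slow ionisation of the carbonate or block attack at the aryl-bearing allyl terminus, so that linear ether or poor catalyst control at C4' results. Silyl transfer from the aryl oxygen to the neighbouring alkoxide is a further hazard. Fallback that sets out from 3: addition of vinylmagnesium bromide (THF, −78 °C) gives racemic 1-[2,3,4-trimethoxy-6-(triisopropylsilyloxy)phenyl]prop-2-en-1-ol, F2. This is coupled directly with alcohol 14 by enantioconvergent iridium-catalysed etherification of the branched carbinol ([Ir(cod)Cl]2, a chiral phosphoramidite–alkene ligand of the enantiomer that gives (R) at C4', catalytic acid promoter, 1,2-dichloroethane, rt), a system known to accept 2,6-dialkoxyaryl vinyl carbinols. It comes back to the route at 17.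

3. Step 9. An uncatalysed, chelation-assisted addition to the hindered aldehyde flanked by two oxygen substituents may compete with the ligand-bound pathway and erode the enantioselectivity at C4. Any minor enantiomer would, however, appear after step 10 as a separable diastereomer. Fallback that sets out from 10: addition of commercial lithium phenylacetylide (THF, −78 °C) gives the racemic propargylic alcohol 1-[2-(benzyloxy)-3,4-dimethoxy-6-(triisopropylsilyloxy)phenyl]-3-phenylprop-2-yn-1-ol, F3. Oxidation with MnO2 (CH2Cl2, rt) gives the ynone 1-[2-(benzyloxy)-3,4-dimethoxy-6-(triisopropylsilyloxy)phenyl]-3-phenylprop-2-yn-1-one, F4. Corey–Bakshi–Shibata reduction ((S)-Me-CBS, BH3·SMe2, THF, −30 °C; the hindered aryl as the large group) should give the (R)-propargylic alcohol, F5. Trans-hydroalumination with NaAlH2(OCH2CH2OMe)2 (THF, 0 °C) comes back to the route at 14.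

**Further compounds**

F1 | step 13 | 3,3'-bis(phenylselanyl) derivative of 23 (each ring 2,3-trans, 3,4-cis) | COc1cc2c(c(OCc3ccccc3)c1OC)[C@H](O[C@@H]1[C@H]([Se]c3ccccc3)[C@@H](c3ccccc3)Oc3cc(OC)c(OC)c(OC)c31)[C@H]([Se]c1ccccc1)[C@@H](c1ccccc1)O2
F2 | step 10 | racemic 1-[2,3,4-trimethoxy-6-(triisopropylsilyloxy)phenyl]prop-2-en-1-ol | C=CC(O)c1c(O[Si](C(C)C)(C(C)C)C(C)C)cc(OC)c(OC)c1OC
F3 | step 9 | racemic 1-[2-(benzyloxy)-3,4-dimethoxy-6-(triisopropylsilyloxy)phenyl]-3-phenylprop-2-yn-1-ol | COc1cc(O[Si](C(C)C)(C(C)C)C(C)C)c(c(OCc2ccccc2)c1OC)C(O)C#Cc1ccccc1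
F4 | step 9 | 1-[2-(benzyloxy)-3,4-dimethoxy-6-(triisopropylsilyloxy)phenyl]-3-phenylprop-2-yn-1-one | COc1cc(O[Si](C(C)C)(C(C)C)C(C)C)c(c(OCc2ccccc2)c1OC)C(=O)C#Cc1ccccc1
F5 | step 9 | (R)-1-[2-(benzyloxy)-3,4-dimethoxy-6-(triisopropylsilyloxy)phenyl]-3-phenylprop-2-yn-1-ol | COc1cc(O[Si](C(C)C)(C(C)C)C(C)C)c(c(OCc2ccccc2)c1OC)[C@H](O)C#Cc1ccccc1
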